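**Plan** (hydrindane numbering: C1 bears the 2-methylbutanoate, C2 is the ketone, C3 the acetoxyethyl arm, C3a/C7a the ring fusion, C4 the isopropyl group, C6 the enoate, C7 the methylidene)
1. Retrosynthesis: the three esters come off first; the C7 methylidene comes from Cope elimination of a C7 CH2NMe2 group; the β-hydroxy ketone C2(=O)–C3–CH(OH)CH3 comes from an isoxazoline.
2. The cyclopentanone is cut at C2–C3 (and the carbinol C–O) by an intramolecular silyl nitronate–alkene cycloaddition between a nitro-aldol arm on C7a and a (Z)-propenyl arm on C3a; the cyclohexane is cut at C7–C7a and C3a–C4 by a Diels–Alder reaction.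
3. Enabling feature: in ring C3a–C4–C5–C6–C7–C7a the C6 oxygen next to C5H2 makes C4–C5–C6–C7 a 2-siloxy-1,3-diene (from 5-methylhex-3-en-2-one, which brings the isopropyl group). The trans ring-fusion bond C3a–C7a is an (E)-alkene whose ends carry the two arms of the later five-membered ring: (E)-4,4-dimethoxybut-2-enal (CHO → C3 arm, acetal → masked C1).
4. Forward order: six-membered ring (step 2); C4, C7 and C6 adjusted on the cyclohexenone; five-membered ring closed onto it (step 11); acyl groups and the methylidene last.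
5. Stereochemistry: C3a/C7a trans from the (E)-dienophile, absolute sense from the chiral boron catalyst; C4 by dissolving-metal reduction; C6 by bulky hydride; C1 by catalytic asymmetric nitroaldol; C3 and the side-chain carbinol from the (Z)-alkene geometry and allylic 1,3-strain; the 2-methylbutanoyl centre is bought.

Key step: step 2

Remark: (E)-5-methylhex-3-en-2-one, (E)-4,4-dimethoxybut-2-enal, (E)-3-methylpent-2-enoic acid and (R)-2-methylbutanoic acid are taken as purchasable.
Remark: the antipodes of the oxazaborolidine (step 2) and of the bis(oxazoline) ligand (step 10) are those assumed to give the required face; if the sense is the opposite, only the catalyst antipode changes.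

Step 1
Reactants: 1 (3E)-5-methylhex-3-en-2-one
Product: 2 triisopropyl{[(3E)-5-methylhexa-1,3-dien-2-yl]oxy}silane
Conditions: LiN(iPr)2, THF, −78 °C; iPr3SiOTf, −78 → 0 °C
Reagents that add atoms: triisopropylsilyl trifluoromethanesulfonate, CC(C)[Si](C(C)C)(C(C)C)OS(=O)(=O)C(F)(F)F
Why: Kinetic deprotonation of the methyl group gives the cross-conjugated enolate, and O-silylation (silyl enol ether formation) should give the 2-siloxy diene with the (E)-alkene untouched.

Step 2
Reactants: 2 triisopropyl{[(3E)-5-methylhexa-1,3-dien-2-yl]oxy}silane; 3 (2E)-4,4-dimethoxybut-2-enal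
Product: 4 (1R,2R,6R)-6-(dimethoxymethyl)-2-(propan-2-yl)-4-[(triisopropylsilyl)oxy]cyclohex-3-ene-1-carbaldehyde
Conditions: (S)-3,3-diphenyl-1-(o-tolyl)tetrahydro-1H,3H-pyrrolo[1,2-c][1,3,2]oxazaborole (20 mol %), HNTf2 (18 mol %), CH2Cl2, −78 → −40 °C; Et3N quench
Reagents that add atoms: none
Why: The enal, bound through its formyl oxygen to the cationic boron, should undergo a concerted but asynchronous normal-demand [4+2] cycloaddition in which the terminal CH2 of the diene (future C7) bonds first to the acetal-bearing β-carbon (future C7a) and the isopropyl-bearing terminus (future C4) then bonds to the formyl-bearing α-carbon (future C3a). The closest known reaction type is the oxazaborolidinium-catalysed enantioselective Diels–Alder reaction of 2-(trialkylsilyloxy)-1,3-dienes with α,β-unsaturated aldehydes. The only ring formed, the cyclohexene, closes by suprafacial–suprafacial 4π+2π addition through a boat-like transition state. C3a and C7a are trans because the (E)-geometry of the dienophile is retained, and their absolute configuration is set by the catalyst, which must expose the Re,Re face of the enal. The third new centre (future C4, expected cis to the formyl group by the endo rule) is not needed, since step 4 erases it and both epimers converge. The step needs regioselectivity, secured because the siloxy and alkyl groups both make the CH2 terminus the nucleophilic end; it also needs the acetal to survive the Lewis acid, which should hold at low temperature because ionisation would give an oxocarbenium ion conjugated to the formyl group.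

Step 3
Reactants: 4 (1R,2R,6R)-6-(dimethoxymethyl)-2-(propan-2-yl)-4-[(triisopropylsilyl)oxy]cyclohex-3-ene-1-carbaldehyde
Product: 5 {[(3S,4R,5R)-5-(dimethoxymethyl)-3-(propan-2-yl)-4-[(1Z)-prop-1-en-1-yl]cyclohex-1-en-1-yl]oxy}tri(propan-2-yl)silane
Conditions: EtPPh3Br, KN(SiMe3)2, THF, 0 °C; then 4, −78 °C → rt
Reagents that add atoms: ethyltriphenylphosphonium bromide, CC[P+](c1ccccc1)(c1ccccc1)c1ccccc1.[Br-]
Why: A salt-free Wittig reaction of the non-stabilised ylide should give the (Z)-propenyl group under kinetic control, the low temperature guarding the aldehyde α-centre and the silyl enol ether being inert.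

Step 4
Reactants: 5 {[(3S,4R,5R)-5-(dimethoxymethyl)-3-(propan-2-yl)-4-[(1Z)-prop-1-en-1-yl]cyclohex-1-en-1-yl]oxy}tri(propan-2-yl)silane
Product: 6 (4S,5R)-5-(dimethoxymethyl)-3-(propan-2-yl)-4-[(1Z)-prop-1-en-1-yl]cyclohex-2-en-1-one
Conditions: Pd(OAc)2 (1.1 equiv), MeCN, rt → 40 °C
Reagents that add atoms: none
Why: Saegusa–Ito oxidation: the palladium enolate formed from the silyl enol ether can lose only the hydrogen on the isopropyl-bearing carbon, so the 3-isopropyl enone should form regiospecifically and the unwanted centre from step 2 is removed.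

Step 5
Reactants: 6 (4S,5R)-5-(dimethoxymethyl)-3-(propan-2-yl)-4-[(1Z)-prop-1-en-1-yl]cyclohex-2-en-1-one
Product: 7 (4S,5S,6S)-6-[(dimethylamino)methyl]-5-(dimethoxymethyl)-3-(propan-2-yl)-4-[(1Z)-prop-1-en-1-yl]cyclohex-2-en-1-one
Conditions: LiN(iPr)2, THF, −78 °C; CH2=NMe2+ I−, −78 → 0 °C
Reagents that add atoms: dimethyl(methylidene)ammonium iodide, C=[N+](C)C.[I-]
Why: Kinetic α′-deprotonation of the enone (the only enolisable α-position) and a Mannich reaction with the preformed iminium salt should place the one-carbon handle at the future C7, trans to its neighbour; this centre is removed in step 14.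

Step 6
Reactants: 7 (4S,5S,6S)-6-[(dimethylamino)methyl]-5-(dimethoxymethyl)-3-(propan-2-yl)-4-[(1Z)-prop-1-en-1-yl]cyclohex-2-en-1-one
Product: 8 (2S,3S,4R,5R)-2-[(dimethylamino)methyl]-3-(dimethoxymethyl)-5-(propan-2-yl)-4-[(1Z)-prop-1-en-1-yl]cyclohexan-1-one
Conditions: Li, NH3(l)/THF, t-BuOH (1 equiv), −78 °C; NH4Cl
Reagents that add atoms: none
Why: Dissolving-metal conjugate reduction protonates the β-carbon axially on the chair that keeps the neighbouring groups equatorial, so the isopropyl group should end equatorial and trans to the propenyl group; the isolated (Z)-alkene, acetal and amine are inert.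

Step 7
Reactants: 8 (2S,3S,4R,5R)-2-[(dimethylamino)methyl]-3-(dimethoxymethyl)-5-(propan-2-yl)-4-[(1Z)-prop-1-en-1-yl]cyclohexan-1-one
Product: 9 (1S,2S,3S,4R,5R)-2-[(dimethylamino)methyl]-3-(dimethoxymethyl)-5-(propan-2-yl)-4-[(1Z)-prop-1-en-1-yl]cyclohexan-1-ol
Conditions: LiBH(s-Bu)3 (L-Selectride), THF, −78 °C; aq. NaOH work-up without peroxide
Reagents that add atoms: none
Why: The bulky hydride should attack the all-equatorial cyclohexanone from the equatorial side and give the axial alcohol (future C6), and omitting peroxide spares the amine.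

Step 8
Reactants: 9 (1S,2S,3S,4R,5R)-2-[(dimethylamino)methyl]-3-(dimethoxymethyl)-5-(propan-2-yl)-4-[(1Z)-prop-1-en-1-yl]cyclohexan-1-ol; 10 (2E)-3-methylpent-2-enoic acid
Product: 11 (1S,2S,3S,4R,5R)-2-[(dimethylamino)methyl]-3-(dimethoxymethyl)-5-(propan-2-yl)-4-[(1Z)-prop-1-en-1-yl]cyclohexyl (2E)-3-methylpent-2-enoate
Conditions: DCC, DMAP, CH2Cl2, 0 °C → rt
Reagents that add atoms: none
Why: Steglich esterification of the only hydroxyl group should proceed with retention at carbon and without isomerising the enoate.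

Step 9
Reactants: 11 (1S,2S,3S,4R,5R)-2-[(dimethylamino)methyl]-3-(dimethoxymethyl)-5-(propan-2-yl)-4-[(1Z)-prop-1-en-1-yl]cyclohexyl (2E)-3-methylpent-2-enoate
Product: 12 (1S,2S,3S,4R,5R)-2-[(dimethylamino)methyl]-3-formyl-5-(propan-2-yl)-4-[(1Z)-prop-1-en-1-yl]cyclohexyl (2E)-3-methylpent-2-enoate
Conditions: 2 M aq. HCl/THF, 0 °C → rt; then NaHCO3
Reagents that add atoms: water, O
Why: Acetal hydrolysis should unmask the aldehyde while the ester and alkenes survive dilute acid; the α-centre is already in its stable trans,trans arrangement.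

Step 10
Reactants: 12 (1S,2S,3S,4R,5R)-2-[(dimethylamino)methyl]-3-formyl-5-(propan-2-yl)-4-[(1Z)-prop-1-en-1-yl]cyclohexyl (2E)-3-methylpent-2-enoate
Product: 13 (1S,2S,3S,4R,5R)-2-[(dimethylamino)methyl]-3-[(1R)-1-hydroxy-2-nitroethyl]-5-(propan-2-yl)-4-[(1Z)-prop-1-en-1-yl]cyclohexyl (2E)-3-methylpent-2-enoate
Conditions: MeNO2 (10 equiv), Cu(OAc)2·H2O (10 mol %), 2,2'-(propane-2,2-diyl)bis[(3aR,8aS)-8,8a-dihydro-3aH-indeno[1,2-d]oxazole] (11 mol %), EtOH, rt
Reagents that add atoms: nitromethane, C[N+](=O)[O-]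
Why: A catalytic asymmetric Henry reaction adds the last ring carbon and should set the carbinol (future C1) under catalyst control, since the two ring neighbours of the aldehyde give little substrate bias and the acetate base is too mild to cause retro-addition.

Step 11
Reactants: 13 (1S,2S,3S,4R,5R)-2-[(dimethylamino)methyl]-3-[(1R)-1-hydroxy-2-nitroethyl]-5-(propan-2-yl)-4-[(1Z)-prop-1-en-1-yl]cyclohexyl (2E)-3-methylpent-2-enoate
Product: 16 tricyclic 1-hydroxy isoxazoline (full description in the compound list), via bis-silylated nitronate 14 (not isolated), via N-silyloxyisoxazolidine 15 (not isolated)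
Conditions: Me3SiCl, Et3N, MeCN, rt → 50 °C; then 1 M aq. HCl/THF, rt
Reagents that add atoms: none
Why: In an intramolecular silyl nitronate–olefin cycloaddition the nitronate carbon should bond to the nearer alkene carbon and close the trans-fused cyclopentane; allylic 1,3-strain holds H3a in the plane of the (Z)-alkene so the dipole adds from the C7a side (H3 trans to H3a), the (Z)-geometry is transferred by syn addition to give the syn-aldol carbinol centre, and acid then eliminates silanol and cleaves the transient silyl ether.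

Step 12
Reactants: 16 tricyclic 1-hydroxy isoxazoline; 17 (2R)-2-methylbutanoic acid
Product: 18 tricyclic isoxazoline 1-[(2R)-2-methylbutanoate]
Conditions: DCC, DMAP, CH2Cl2, rt
Reagents that add atoms: none
Why: Steglich esterification of the only free hydroxyl group, done while the ketone is still masked as the isoxazoline, avoids α-ketol chemistry and should not racemise the simple α-branched acid.

Step 13
Reactants: 18 tricyclic isoxazoline 1-[(2R)-2-methylbutanoate]
Product: 19 (1R,3R,3aR,4R,6S,7S,7aS)-7-[(dimethylamino)methyl]-3-[(1S)-1-hydroxyethyl]-1-{[(2R)-2-methylbutanoyl]oxy}-2-oxo-4-(propan-2-yl)octahydro-1H-inden-6-yl (2E)-3-methylpent-2-enoate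
Conditions: Mo(CO)6, MeCN/H2O (15:1), 80 °C
Reagents that add atoms: water, O
Why: Zerovalent molybdenum should cleave the N–O bond reductively and the resulting β-hydroxy imine hydrolyses to the β-hydroxy ketone without touching the enoate; it is run before any allylic ester exists.

Step 14
Reactants: 19 (1R,3R,3aR,4R,6S,7S,7aS)-7-[(dimethylamino)methyl]-3-[(1S)-1-hydroxyethyl]-1-{[(2R)-2-methylbutanoyl]oxy}-2-oxo-4-(propan-2-yl)octahydro-1H-inden-6-yl (2E)-3-methylpent-2-enoate
Product: 21 7-methylidene hydroxy ketone (full name in the compound list), via amine N-oxide 20 (not isolated)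
Conditions: mCPBA (1.0 equiv), CH2Cl2, −20 °C; filtration through basic Al2O3; then THF, 55 °C
Reagents that add atoms: none
Why: N-oxidation is much faster than any other oxidation open to the peracid, and the Cope elimination can take only H7 in its syn five-membered transition state, so the exocyclic methylidene should form regiospecifically under near-neutral conditions.

Step 15
Reactants: 21 7-methylidene hydroxy ketone
Product: 22 (1R,3R,3aR,4R,6S,7aS)-3-[(1S)-1-(acetyloxy)ethyl]-1-{[(2R)-2-methylbutanoyl]oxy}-7-methylidene-2-oxo-4-(propan-2-yl)octahydro-1H-inden-6-yl (2E)-3-methylpent-2-enoate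
Conditions: Ac2O, pyridine, 0 °C → rt
Reagents that add atoms: acetic anhydride, CC(=O)OC(C)=O
Why: Acetylation of the one remaining hydroxyl group without a stronger base should avoid β-elimination of the new acetate.

**Compound list**
1 | (3E)-5-methylhex-3-en-2-one | CC(=O)/C=C/C(C)C | starting material
2 | triisopropyl{[(3E)-5-methylhexa-1,3-dien-2-yl]oxy}silane | C=C(O[Si](C(C)C)(C(C)C)C(C)C)/C=C/C(C)C | intermediate
3 | (2E)-4,4-dimethoxybut-2-enal | O=C/C=C/C(OC)OC | starting material
4 | (1R,2R,6R)-6-(dimethoxymethyl)-2-(propan-2-yl)-4-[(triisopropylsilyl)oxy]cyclohex-3-ene-1-carbaldehyde (endo adduct drawn; its C2 epimer converges at 6) | C1[C@@H](C(OC)OC)[C@H](C=O)[C@H](C(C)C)C=C1O[Si](C(C)C)(C(C)C)C(C)C | intermediate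
5 | {[(3S,4R,5R)-5-(dimethoxymethyl)-3-(propan-2-yl)-4-[(1Z)-prop-1-en-1-yl]cyclohex-1-en-1-yl]oxy}tri(propan-2-yl)silane | C1[C@@H](C(OC)OC)[C@H](/C=C\C)[C@H](C(C)C)C=C1O[Si](C(C)C)(C(C)C)C(C)C | intermediate
6 | (4S,5R)-5-(dimethoxymethyl)-3-(propan-2-yl)-4-[(1Z)-prop-1-en-1-yl]cyclohex-2-en-1-one | O=C1C[C@@H](C(OC)OC)[C@H](/C=C\C)C(C(C)C)=C1 | intermediate
7 | (4S,5S,6S)-6-[(dimethylamino)methyl]-5-(dimethoxymethyl)-3-(propan-2-yl)-4-[(1Z)-prop-1-en-1-yl]cyclohex-2-en-1-one | O=C1[C@H](CN(C)C)[C@@H](C(OC)OC)[C@H](/C=C\C)C(C(C)C)=C1 | intermediate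
8 | (2S,3S,4R,5R)-2-[(dimethylamino)methyl]-3-(dimethoxymethyl)-5-(propan-2-yl)-4-[(1Z)-prop-1-en-1-yl]cyclohexan-1-one | O=C1[C@H](CN(C)C)[C@@H](C(OC)OC)[C@H](/C=C\C)[C@@H](C(C)C)C1 | intermediate
9 | (1S,2S,3S,4R,5R)-2-[(dimethylamino)methyl]-3-(dimethoxymethyl)-5-(propan-2-yl)-4-[(1Z)-prop-1-en-1-yl]cyclohexan-1-ol | O[C@@H]1[C@H](CN(C)C)[C@@H](C(OC)OC)[C@H](/C=C\C)[C@@H](C(C)C)C1 | intermediate
10 | (2E)-3-methylpent-2-enoic acid | CC/C(C)=C/C(=O)O | starting material
11 | (1S,2S,3S,4R,5R)-2-[(dimethylamino)methyl]-3-(dimethoxymethyl)-5-(propan-2-yl)-4-[(1Z)-prop-1-en-1-yl]cyclohexyl (2E)-3-methylpent-2-enoate | CC/C(C)=C/C(=O)O[C@@H]1[C@H](CN(C)C)[C@@H](C(OC)OC)[C@H](/C=C\C)[C@@H](C(C)C)C1 | intermediate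
12 | (1S,2S,3S,4R,5R)-2-[(dimethylamino)methyl]-3-formyl-5-(propan-2-yl)-4-[(1Z)-prop-1-en-1-yl]cyclohexyl (2E)-3-methylpent-2-enoate | CC/C(C)=C/C(=O)O[C@@H]1[C@H](CN(C)C)[C@@H](C=O)[C@H](/C=C\C)[C@@H](C(C)C)C1 | intermediate
13 | (1S,2S,3S,4R,5R)-2-[(dimethylamino)methyl]-3-[(1R)-1-hydroxy-2-nitroethyl]-5-(propan-2-yl)-4-[(1Z)-prop-1-en-1-yl]cyclohexyl (2E)-3-methylpent-2-enoate | CC/C(C)=C/C(=O)O[C@@H]1[C@H](CN(C)C)[C@@H]([C@@H](O)C[N+](=O)[O-])[C@H](/C=C\C)[C@@H](C(C)C)C1 | intermediate
14 | trimethylsilyl nitronate of the O-trimethylsilyl ether of 13 | CC/C(C)=C/C(=O)O[C@@H]1[C@H](CN(C)C)[C@@H]([C@@H](O[Si](C)(C)C)C=[N+]([O-])O[Si](C)(C)C)[C@H](/C=C\C)[C@@H](C(C)C)C1 | intermediate (not isolated)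
15 | N-(trimethylsilyloxy)isoxazolidine cycloadduct of 14 (new bond C2–C3; H2 cis to H3; 1-OSiMe3) | CC/C(C)=C/C(=O)O[C@@H]1[C@H](CN(C)C)[C@@H]2[C@H]([C@@H]3[C@H](C)ON(O[Si](C)(C)C)[C@@H]3[C@@H]2O[Si](C)(C)C)[C@@H](C(C)C)C1 | intermediate (not isolated)
16 | tricyclic 1-hydroxy isoxazoline: trans-fused hydrindane whose C2 is the C=N carbon of a 2-isoxazoline closed through O to the (S)-CH(CH3) carbon on C3; (1R)-OH, H3 trans to H3a, 7-CH2NMe2, 6-O-[(2E)-3-methylpent-2-enoyl]; other centres as in 19 | CC/C(C)=C/C(=O)O[C@@H]1[C@H](CN(C)C)[C@@H]2[C@H]([C@@H]3[C@H](C)ON=C3[C@@H]2O)[C@@H](C(C)C)C1 | intermediate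
17 | (2R)-2-methylbutanoic acid | CC[C@@H](C)C(=O)O | starting material
18 | 16 acylated at O1 with the (2R)-2-methylbutanoyl group | CC/C(C)=C/C(=O)O[C@@H]1[C@H](CN(C)C)[C@@H]2[C@H]([C@@H]3[C@H](C)ON=C3[C@@H]2OC(=O)[C@H](C)CC)[C@@H](C(C)C)C1 | intermediate
19 | (1R,3R,3aR,4R,6S,7S,7aS)-7-[(dimethylamino)methyl]-3-[(1S)-1-hydroxyethyl]-1-{[(2R)-2-methylbutanoyl]oxy}-2-oxo-4-(propan-2-yl)octahydro-1H-inden-6-yl (2E)-3-methylpent-2-enoate | CC/C(C)=C/C(=O)O[C@@H]1[C@H](CN(C)C)[C@@H]2[C@H]([C@H]([C@H](C)O)C(=O)[C@@H]2OC(=O)[C@H](C)CC)[C@@H](C(C)C)C1 | intermediate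
20 | N-oxide of 19 | CC/C(C)=C/C(=O)O[C@@H]1[C@H](C[N+](C)(C)[O-])[C@@H]2[C@H]([C@H]([C@H](C)O)C(=O)[C@@H]2OC(=O)[C@H](C)CC)[C@@H](C(C)C)C1 | intermediate (not isolated)
21 | (1R,3R,3aR,4R,6S,7aS)-3-[(1S)-1-hydroxyethyl]-1-{[(2R)-2-methylbutanoyl]oxy}-7-methylidene-2-oxo-4-(propan-2-yl)octahydro-1H-inden-6-yl (2E)-3-methylpent-2-enoate | CC/C(C)=C/C(=O)O[C@@H]1C(=C)[C@@H]2[C@H]([C@H]([C@H](C)O)C(=O)[C@@H]2OC(=O)[C@H](C)CC)[C@@H](C(C)C)C1 | intermediate
22 | (1R,3R,3aR,4R,6S,7aS)-3-[(1S)-1-(acetyloxy)ethyl]-1-{[(2R)-2-methylbutanoyl]oxy}-7-methylidene-2-oxo-4-(propan-2-yl)octahydro-1H-inden-6-yl (2E)-3-methylpent-2-enoate | C=C1[C@@H]2[C@H]([C@H]([C@H](C)OC(C)=O)C(=O)[C@@H]2OC(=O)[C@H](C)CC)[C@@H](C(C)C)C[C@@H]1OC(=O)/C=C(\C)CC | target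

Total step count: 15. Longest linear sequence: 15 steps (1 → 22).

**Steps most likely to fail**

Step 2. The catalyst may give poor enantioface control with this β-substituted enal, or the strong Lewis acid may ionise the acetal and divert the silyl enol ether into Mukaiyama-type addition. The fallback uses a covalently bound auxiliary and no acid; it sets out from 3 and returns at 6. (2S,5S)-2,5-Diphenylpyrrolidine and (E)-4-methoxybut-3-en-2-one are condensed (THF, 50 °C) to (3E)-4-[(2S,5S)-2,5-diphenylpyrrolidin-1-yl]but-3-en-2-one F1. O-Silylation (KN(SiMe3)2, t-BuMe2SiCl, THF, −78 °C) gives (2S,5S)-1-[(1E)-3-[(tert-butyldimethylsilyl)oxy]buta-1,3-dien-1-yl]-2,5-diphenylpyrrolidine F2. Thermal cycloaddition of F2 with 3 (toluene, −20 °C → rt) should give the amino silyl enol ether aldehyde F3, the phenyl group of the auxiliary shielding one diene face. Wittig ethylidenation as in step 3 gives the (Z)-propenyl compound F4, and HF·pyridine (MeCN, 0 °C) removes silyl group and auxiliary to give (4R,5R)-5-(dimethoxymethyl)-4-[(1Z)-prop-1-en-1-yl]cyclohex-2-en-1-one F5. Conjugate addition of i-PrMgCl with CuBr·SMe2 (THF, −40 °C), followed in the same flask by N-tert-butylbenzenesulfinimidoyl chloride to dehydrogenate the enolate, leads to 6.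

Step 10. The amine in the substrate may trigger an uncatalysed background addition, or the ring may override the catalyst, so the new carbinol forms with poor control. The fallback sets the centre by reduction instead of C–C bond formation; it sets out from 12 and returns at 13. Nitromethane with catalytic tetramethylguanidine gives the epimeric nitro alcohols F6. Oxidation with the triacetoxy periodinane (CH2Cl2, NaHCO3) gives the α-nitro ketone F7. Asymmetric transfer hydrogenation with RuCl(p-cymene)[(R,R)-TsDPEN] in HCO2H/Et3N (catalyst antipode chosen for the (R)-carbinol) should give 13.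

Step 11. The silyl nitronate is a weak dipole and may cyclise too slowly onto the 1,2-disubstituted alkene, letting desilylation and retro-nitroaldol cleavage compete. The fallback uses the more reactive nitrile oxide on a robustly protected alcohol; it sets out from 13 and returns at 16. Silylation (t-BuMe2SiOTf, 2,6-lutidine, CH2Cl2, −78 °C) gives the silyl ether F8. Dehydration with PhNCO and catalytic Et3N (benzene, rt → 60 °C) generates the nitrile oxide F9, which should cyclise with the same allylic 1,3-strain control to the silylated isoxazoline F10. HF·pyridine (THF, 0 °C → rt) then gives 16.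

**Further compounds**
F1 | step 2 | (3E)-4-[(2S,5S)-2,5-diphenylpyrrolidin-1-yl]but-3-en-2-one | CC(=O)/C=C/N1[C@H](c2ccccc2)CC[C@H]1c1ccccc1
F2 | step 2 | (2S,5S)-1-[(1E)-3-[(tert-butyldimethylsilyl)oxy]buta-1,3-dien-1-yl]-2,5-diphenylpyrrolidine | C=C(O[Si](C)(C)C(C)(C)C)/C=C/N1[C@H](c2ccccc2)CC[C@H]1c1ccccc1
F3 | step 2 | (1S,2R,6R)-4-[(tert-butyldimethylsilyl)oxy]-6-(dimethoxymethyl)-2-[(2S,5S)-2,5-diphenylpyrrolidin-1-yl]cyclohex-3-ene-1-carbaldehyde | C1[C@@H](C(OC)OC)[C@H](C=O)[C@H](N2[C@H](c3ccccc3)CC[C@H]2c2ccccc2)C=C1O[Si](C)(C)C(C)(C)C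
F4 | step 2 | (2S,5S)-1-[(1S,5R,6S)-3-[(tert-butyldimethylsilyl)oxy]-5-(dimethoxymethyl)-6-[(1Z)-prop-1-en-1-yl]cyclohex-2-en-1-yl]-2,5-diphenylpyrrolidine | C1[C@@H](C(OC)OC)[C@H](/C=C\C)[C@H](N2[C@H](c3ccccc3)CC[C@H]2c2ccccc2)C=C1O[Si](C)(C)C(C)(C)C
F5 | step 2 | (4R,5R)-5-(dimethoxymethyl)-4-[(1Z)-prop-1-en-1-yl]cyclohex-2-en-1-one | O=C1C[C@@H](C(OC)OC)[C@H](/C=C\C)C=C1
F6 | step 10 | epimeric mixture at the carbinol carbon of (1S,2S,3S,4R,5R)-2-[(dimethylamino)methyl]-3-(1-hydroxy-2-nitroethyl)-5-(propan-2-yl)-4-[(1Z)-prop-1-en-1-yl]cyclohexyl (2E)-3-methylpent-2-enoate | CC/C(C)=C/C(=O)O[C@@H]1[C@H](CN(C)C)[C@@H](C(O)C[N+](=O)[O-])[C@H](/C=C\C)[C@@H](C(C)C)C1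
F7 | step 10 | (1S,2S,3S,4R,5R)-2-[(dimethylamino)methyl]-3-(nitroacetyl)-5-(propan-2-yl)-4-[(1Z)-prop-1-en-1-yl]cyclohexyl (2E)-3-methylpent-2-enoate | CC/C(C)=C/C(=O)O[C@@H]1[C@H](CN(C)C)[C@@H](C(=O)C[N+](=O)[O-])[C@H](/C=C\C)[C@@H](C(C)C)C1
F8 | step 11 | O-(tert-butyldimethylsilyl) ether of 13 | CC/C(C)=C/C(=O)O[C@@H]1[C@H](CN(C)C)[C@@H]([C@@H](O[Si](C)(C)C(C)(C)C)C[N+](=O)[O-])[C@H](/C=C\C)[C@@H](C(C)C)C1
F9 | step 11 | nitrile oxide from F8 | CC/C(C)=C/C(=O)O[C@@H]1[C@H](CN(C)C)[C@@H]([C@@H](O[Si](C)(C)C(C)(C)C)C#[N+][O-])[C@H](/C=C\C)[C@@H](C(C)C)C1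
F10 | step 11 | O1-(tert-butyldimethylsilyl) ether of 16 | CC/C(C)=C/C(=O)O[C@@H]1[C@H](CN(C)C)[C@@H]2[C@H]([C@@H]3[C@H](C)ON=C3[C@@H]2O[Si](C)(C)C(C)(C)C)[C@@H](C(C)C)C1
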